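Both cyclopenta[c]pyridine units are cut at C4a–C5. With C3 as a lactam carbonyl and C4=C4a a double bond, C4a is the β-carbon of an unsaturated amide and sits one bond from C7a, whose C7–C6–C5 chain can deliver a C5 radical to it only from its own face; this is the feature used. One silane-mediated radical operation closes both cyclopentane rings 5-exo and fixes both cis ring fusions. The precursor is penta-O-benzyl-(+)-catechin carrying at C6 and C8 of ring A two trans-5,6-disubstituted 1,3-dimethyl-5,6-dihydropyridin-2-ones, each with an (S)-4-iodobutan-2-yl chain, built by sulfinyl imine allylation and ring-closing metathesis.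

Key step: step 16

Remark: C1–C7a are the atoms of each cyclopenta[c]pyridine unit (C1 aryl-bearing, N2, C3, C4 and C7 methyl-bearing, C4a and C7a at the ring fusion); "C6 and C8 of ring A" are flavan positions.
Remark: steps 10, 11 and 13 each incorporate two molecules of the partner (14, 7 and 19), one on each arm; the second molecule is given on the line of reagents that add atoms.
Assumption: in step 11 the γ-substituted allylindium reagent is taken to add anti (nitrogen at C1 versus the branch at C7a) to the N-tert-butanesulfinyl aldimines; this rests on transition-state reasoning, not on secure precedent for this substrate, and the first fallback covers the opposite outcome.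

Step 1
Reactants: 1 (R)-citronellol
Product: 2 (R)-citronellyl tert-butyldimethylsilyl ether
Conditions: TBSCl, imidazole, CH2Cl2, 0 °C to rt
Reagents that add atoms: tert-butyldimethylsilyl chloride, CC(C)(C)[Si](C)(C)Cl
Why: Standard silyl ether formation masks the oxygen that later becomes the C5 leaving group and does not touch the terpene stereocentre, the future C7.

Step 2
Reactants: 2 (R)-citronellyl tert-butyldimethylsilyl ether
Product: 4 (R)-6-[(tert-butyldimethylsilyl)oxy]-4-methylhexanal, via secondary ozonide 3 (not isolated)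
Conditions: O3, CH2Cl2, −78 °C; then PPh3, −78 °C to rt
Reagents that add atoms: ozone, [O-][O+]=O
Why: Ozonolysis with reductive work-up cleaves the only alkene and leaves the aldehyde whose carbon becomes the allylic terminus, with no effect on the stereocentre.

Step 3
Reactants: 4 (R)-6-[(tert-butyldimethylsilyl)oxy]-4-methylhexanal
Product: 5 (S,E)-6-[(tert-butyldimethylsilyl)oxy]-4-methylhex-2-enal
Conditions: IBX (1.3 equiv), DMSO/fluorobenzene, 65 °C
Reagents that add atoms: none
Why: IBX-mediated α,β-dehydrogenation of an aldehyde through its enol should give the E-enal, and the methyl-bearing γ-carbon is not enolised under these weakly acidic conditions when only a slight excess of oxidant is used.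

Step 4
Reactants: 5 (S,E)-6-[(tert-butyldimethylsilyl)oxy]-4-methylhex-2-enal
Product: 6 (S,E)-6-[(tert-butyldimethylsilyl)oxy]-4-methylhex-2-en-1-ol
Conditions: NaBH4, CeCl3·7H2O, MeOH, −20 °C
Reagents that add atoms: none
Why: Luche reduction delivers hydride 1,2 to the enal, so the E-alkene and the allylic stereocentre are kept.

Step 5
Reactants: 6 (S,E)-6-[(tert-butyldimethylsilyl)oxy]-4-methylhex-2-en-1-ol
Product: 7 (S,E)-[(6-bromo-3-methylhex-4-en-1-yl)oxy](tert-butyl)dimethylsilane
Conditions: CBr4, PPh3, CH2Cl2, 0 °C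
Reagents that add atoms: tetrabromomethane, BrC(Br)(Br)Br
Why: Appel bromination converts the primary allylic alcohol into the E-allylic bromide by SN2 displacement under neutral conditions that spare the silyl ether.

Step 6
Reactants: 8 (+)-catechin
Product: 9 5,7,3′,4′-tetra-O-benzyl-(+)-catechin
Conditions: BnBr (4.4 equiv), K2CO3, DMF, 0 °C to rt
Reagents that add atoms: benzyl bromide, BrCc1ccccc1
Why: Williamson etherification with a carbonate base benzylates the four phenols, leaves the less acidic 3-hydroxyl free and is mild enough to avoid epimerisation at C2 of the flavan.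

Step 7
Reactants: 9 5,7,3′,4′-tetra-O-benzyl-(+)-catechin
Product: 10 3,5,7,3′,4′-penta-O-benzyl-(+)-catechin
Conditions: NaH, BnBr, Bu4NI (cat.), DMF, 0 °C to rt
Reagents that add atoms: benzyl bromide, BrCc1ccccc1
Why: Williamson etherification of the secondary alkoxide completes the protection, so that no acidic O–H remains for the organometallic steps.

Step 8
Reactants: 10 3,5,7,3′,4′-penta-O-benzyl-(+)-catechin
Product: 11 6,8-dibromo-3,5,7,3′,4′-penta-O-benzyl-(+)-catechin
Conditions: NBS (2.1 equiv), CH2Cl2, −20 °C to rt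
Reagents that add atoms: N-bromosuccinimide, O=C1CCC(=O)N1Br
Why: Electrophilic aromatic bromination takes place at the only two free positions of the trialkoxy ring A (C6 and C8), which is far more electron-rich than the dialkoxy ring B.

Step 9
Reactants: 11 6,8-dibromo-3,5,7,3′,4′-penta-O-benzyl-(+)-catechin
Product: 13 3,5,7,3′,4′-penta-O-benzyl-(+)-catechin-6,8-dicarbaldehyde, via 6,8-dilithio arene 12 (not isolated)
Conditions: t-BuLi (4.4 equiv), THF, −78 °C; then DMF (8 equiv), −78 °C to 0 °C; aq. NH4Cl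
Reagents that add atoms: N,N-dimethylformamide, CN(C)C=O
Why: Double bromine–lithium exchange at −78 °C (two equivalents of t-BuLi per bromide) followed by formylation of each aryllithium with one molecule of DMF gives the dialdehyde, each aryllithium being stabilised by its two flanking alkoxy groups.

Step 10
Reactants: 13 3,5,7,3′,4′-penta-O-benzyl-(+)-catechin-6,8-dicarbaldehyde; 14 (S)-tert-butanesulfinamide (2.4 equiv)
Product: 15 6,8-bis{(E)-[(S)-tert-butanesulfinylimino]methyl}-3,5,7,3′,4′-penta-O-benzyl-(+)-catechin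
Conditions: 14 (2.4 equiv), Ti(OEt)4 (4 equiv), THF, 65 °C
Reagents that add atoms: (S)-tert-butanesulfinamide 14 as the second of the two molecules that condense, CC(C)(C)[S@](=O)N
Why: Ti(OEt)4-mediated condensation (Lewis acid and water scavenger) joins one molecule of 14 to each of the two formyl groups with loss of two molecules of water and gives the two E-configured N-sulfinyl aldimines without touching the sulfur stereocentre.

Step 11
Reactants: 15 bis(N-sulfinyl aldimine); 7 (S,E)-allylic bromide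
Product: 17 6,8-bis{(1R,2S,3S)-1-[(S)-tert-butanesulfinylamino]-5-[(tert-butyldimethylsilyl)oxy]-2-ethenyl-3-methylpentyl}-3,5,7,3′,4′-penta-O-benzyl-(+)-catechin, via allylindium dibromide 16 (not isolated)
Conditions: indium powder (3 equiv), 7 (3 equiv), THF, 60 °C
Reagents that add atoms: (S,E)-allylic bromide 7 as the second of the two molecules that add, CC(C)(C)[Si](C)(C)OCC[C@H](C)/C=C/CBr
Why: Barbier-type indium-mediated allylation of N-tert-butanesulfinyl aldimines takes place at the γ-carbon of the allylindium 16, one molecule per imine, through a closed chair-like transition state in which the metal is held by the sulfinyl group, so the (S)-sulfinyl group should direct attack to the Re face of each imine (C1 R), the branched γ-substituent of the interconverting allylindium should take the position away from the axial aryl group (C7a anti to nitrogen), and C7 is carried in unchanged by 7.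

Step 12
Reactants: 17 bis(homoallylic sulfinamide)
Product: 18 6,8-bis{(1R,2S,3S)-1-[(S)-tert-butanesulfinyl(methyl)amino]-5-[(tert-butyldimethylsilyl)oxy]-2-ethenyl-3-methylpentyl}-3,5,7,3′,4′-penta-O-benzyl-(+)-catechin
Conditions: NaH (3 equiv), MeI (4 equiv), DMF, 0 °C to rt
Reagents that add atoms: iodomethane, CI
Why: N-Alkylation of each sulfinamide anion with one molecule of iodomethane installs the two N-methyl groups while nitrogen is still masked, which excludes over-alkylation and touches no stereocentre.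

Step 13
Reactants: 18 bis(N-methyl sulfinamide); 19 methacryloyl chloride
Product: 21 6,8-bis{(1R,2S,3S)-2-ethenyl-5-hydroxy-3-methyl-1-[methyl(2-methylprop-2-enoyl)amino]pentyl}-3,5,7,3′,4′-penta-O-benzyl-(+)-catechin, via bis(amino alcohol) dihydrochloride 20 (not isolated)
Conditions: HCl (4 M in dioxane), MeOH, 0 °C to rt; concentrate; then 19 (2.4 equiv), CH2Cl2/sat. aq. NaHCO3, 0 °C
Reagents that add atoms: methacryloyl chloride 19 as the second of the two molecules that acylate, C=C(C)C(=O)Cl
Why: Brief acidolysis in methanol removes both tert-butanesulfinyl groups and both silyl ethers in one treatment, and Schotten–Baumann acylation of the crude amine salt, one molecule of 19 per nitrogen, is selective for nitrogen over the primary hydroxyl groups.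

Step 14
Reactants: 21 bis(N-methyl methacrylamide) diol
Product: 22 6,8-bis{(1R,2S,3S)-2-ethenyl-5-iodo-3-methyl-1-[methyl(2-methylprop-2-enoyl)amino]pentyl}-3,5,7,3′,4′-penta-O-benzyl-(+)-catechin
Conditions: I2 (2.6 equiv), PPh3 (2.6 equiv), imidazole (5 equiv), CH2Cl2, 0 °C to rt
Reagents that add atoms: iodine, II
Why: Appel-type iodination converts the primary alcohols into the iodides by SN2 displacement under nearly neutral conditions that leave the acid-sensitive N-acyl benzylic positions and the alkenes intact.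

Step 15
Reactants: 22 bis(N-methyl methacrylamide) di-iodide
Product: 23 6,8-bis{(5R,6R)-5-[(S)-4-iodobutan-2-yl]-1,3-dimethyl-2-oxo-1,2,5,6-tetrahydropyridin-6-yl}-3,5,7,3′,4′-penta-O-benzyl-(+)-catechin
Conditions: second-generation Hoveyda–Grubbs catalyst (10 mol% per ring), toluene, 80 °C, 5 mM, argon sparge
Reagents that add atoms: none
Why: Double ring-closing metathesis between each vinyl group and the methacrylamide alkene, helped by the tertiary amide, closes the two six-membered unsaturated lactams with loss of ethene and creates no stereocentre.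

Step 16
Reactants: 23 bis(iodoalkyl dihydropyridinone)
Product: 24 6,8-bis[(1R,4S,4aS,7S,7aR)-2,4,7-trimethyl-3-oxooctahydro-1H-cyclopenta[c]pyridin-1-yl]-3,5,7,3′,4′-penta-O-benzyl-(+)-catechin
Conditions: (Me3Si)3SiH (2.6 equiv) and AIBN (0.4 equiv) added by syringe pump, toluene, 85 °C, 5 mM
Reagents that add atoms: none
Why: Iodine abstraction by the silyl radical gives a nucleophilic primary C5 radical on each arm, which adds to the electron-poor β-carbon C4a of the unsaturated lactam; the tertiary α-amide radical formed at C4 then takes hydrogen from the silane and carries the chain. The closest known reaction type is the tin or silicon hydride mediated Giese-type cyclisation of alkyl iodides onto α,β-unsaturated lactams and esters. Each cyclopentane ring closes 5-exo-trig by forming C4a–C5. C4a is controlled by the three-atom tether from C7a, which reaches only the face of C4a on which it sits, so both ring fusions must be cis; C4 is set by hydrogen transfer to the open convex face, which should leave the methyl group on the concave face (the epimer of the target, corrected in step 17), while C1, C7a and C7 are untouched. The step needs ring closure to outrun direct reduction of the C5 radical and 1,5-hydrogen transfer from C1–H; this is secured by the slow hydrogen donor (Me3Si)3SiH held at low concentration and by the trans arrangement, in which A(1,3) strain with N-methyl keeps the aryl group axial and therefore the side chain axial over the π-face of C4a. Benzyl ethers and amides are inert under these neutral conditions.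

Step 17
Reactants: 24 bis-lactam with the kinetic C4 configuration
Product: 25 6,8-bis[(1R,4R,4aS,7S,7aR)-2,4,7-trimethyl-3-oxooctahydro-1H-cyclopenta[c]pyridin-1-yl]-3,5,7,3′,4′-penta-O-benzyl-(+)-catechin
Conditions: KOt-Bu, t-BuOH/THF, 60 °C
Reagents that add atoms: none
Why: Reversible enolisation of the tertiary lactams equilibrates C4 only, and the target configuration should be favoured because, with the aryl group axial through A(1,3) strain with N-methyl, the C4 methyl group is equatorial and free of the 1,3-diaxial contact with C7 that the kinetic epimer suffers.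

Step 18
Reactants: 25 bis-lactam with the target C4 configuration
Product: 26 6,8-bis[(1R,4R,4aR,7S,7aR)-2,4,7-trimethyloctahydro-1H-cyclopenta[c]pyridin-1-yl]-3,5,7,3′,4′-penta-O-benzyl-(+)-catechin
Conditions: LiAlH4, THF, reflux; aq. NaOH work-up
Reagents that add atoms: none
Why: LiAlH4 reduction of tertiary lactams gives the N-methylpiperidines directly, with benzyl ethers inert and no stereocentre epimerisable under these conditions.

Step 19
Reactants: 26 penta-O-benzyl bis-amine
Product: 27 6,8-bis[(1R,4R,4aR,7S,7aR)-2,4,7-trimethyloctahydro-1H-cyclopenta[c]pyridin-1-yl]-(+)-catechin (CNP0284716.2)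
Conditions: H2 (1 atm), Pd(OH)2/C, THF/MeOH, rt
Reagents that add atoms: none
Why: Catalytic hydrogenolysis cleaves the five O-benzyl groups, which should react faster than the hindered tertiary benzylic C1–N bonds at atmospheric pressure and room temperature, and touches no stereocentre.

Compound list
1 | (R)-citronellol | OCC[C@H](C)CCC=C(C)C | starting material
2 | (R)-citronellyl tert-butyldimethylsilyl ether | CC(C)(C)[Si](C)(C)OCC[C@H](C)CCC=C(C)C | intermediate
3 | secondary ozonide of 2 (3,3-dimethyl-1,2,4-trioxolane, ring carbon C5 unspecified) | CC(C)(C)[Si](C)(C)OCC[C@H](C)CCC1OOC(C)(C)O1 | intermediate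
4 | (R)-6-[(tert-butyldimethylsilyl)oxy]-4-methylhexanal | CC(C)(C)[Si](C)(C)OCC[C@H](C)CCC=O | intermediate
5 | (S,E)-6-[(tert-butyldimethylsilyl)oxy]-4-methylhex-2-enal | CC(C)(C)[Si](C)(C)OCC[C@H](C)/C=C/C=O | intermediate
6 | (S,E)-6-[(tert-butyldimethylsilyl)oxy]-4-methylhex-2-en-1-ol | CC(C)(C)[Si](C)(C)OCC[C@H](C)/C=C/CO | intermediate
7 | (S,E)-[(6-bromo-3-methylhex-4-en-1-yl)oxy](tert-butyl)dimethylsilane | CC(C)(C)[Si](C)(C)OCC[C@H](C)/C=C/CBr | intermediate
8 | (+)-catechin | O[C@H]1Cc2c(O)cc(O)cc2O[C@@H]1c1ccc(O)c(O)c1 | starting material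
9 | 5,7,3′,4′-tetra-O-benzyl-(+)-catechin | O[C@H]1Cc2c(OCc3ccccc3)cc(OCc3ccccc3)cc2O[C@@H]1c1ccc(OCc2ccccc2)c(OCc2ccccc2)c1 | intermediate
10 | 3,5,7,3′,4′-penta-O-benzyl-(+)-catechin | C(c1ccccc1)O[C@H]1Cc2c(OCc3ccccc3)cc(OCc3ccccc3)cc2O[C@@H]1c1ccc(OCc2ccccc2)c(OCc2ccccc2)c1 | intermediate
11 | 6,8-dibromo-penta-O-benzylcatechin | C(c1ccccc1)O[C@H]1Cc2c(OCc3ccccc3)c(Br)c(OCc3ccccc3)c(Br)c2O[C@@H]1c1ccc(OCc2ccccc2)c(OCc2ccccc2)c1 | intermediate
12 | 6,8-dilithio-penta-O-benzylcatechin | C(c1ccccc1)O[C@H]1Cc2c(OCc3ccccc3)c([Li])c(OCc3ccccc3)c([Li])c2O[C@@H]1c1ccc(OCc2ccccc2)c(OCc2ccccc2)c1 | intermediate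
13 | penta-O-benzylcatechin-6,8-dicarbaldehyde | C(c1ccccc1)O[C@H]1Cc2c(OCc3ccccc3)c(C=O)c(OCc3ccccc3)c(C=O)c2O[C@@H]1c1ccc(OCc2ccccc2)c(OCc2ccccc2)c1 | intermediate
14 | (S)-tert-butanesulfinamide | CC(C)(C)[S@](=O)N | starting material
15 | 6,8-bis[(E)-N-((S)-tert-butanesulfinyl)aldimine] of 13 | C(c1ccccc1)O[C@H]1Cc2c(OCc3ccccc3)c(/C=N/[S@@](=O)C(C)(C)C)c(OCc3ccccc3)c(/C=N/[S@@](=O)C(C)(C)C)c2O[C@@H]1c1ccc(OCc2ccccc2)c(OCc2ccccc2)c1 | intermediate
16 | (S,E)-allylindium dibromide from 7 (drawn as the monomer) | CC(C)(C)[Si](C)(C)OCC[C@H](C)/C=C/C[In](Br)Br | intermediate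
17 | bis(homoallylic sulfinamide), each arm (1R,2S,3S), sulfur S | C(c1ccccc1)O[C@H]1Cc2c(OCc3ccccc3)c([C@H](N[S@@](=O)C(C)(C)C)[C@H]([C@@H](C)CCO[Si](C)(C)C(C)(C)C)C=C)c(OCc3ccccc3)c([C@H](N[S@@](=O)C(C)(C)C)[C@H]([C@@H](C)CCO[Si](C)(C)C(C)(C)C)C=C)c2O[C@@H]1c1ccc(OCc2ccccc2)c(OCc2ccccc2)c1 | intermediate
18 | bis(N-methyl sulfinamide) | C(c1ccccc1)O[C@H]1Cc2c(OCc3ccccc3)c([C@H](N(C)[S@@](=O)C(C)(C)C)[C@H]([C@@H](C)CCO[Si](C)(C)C(C)(C)C)C=C)c(OCc3ccccc3)c([C@H](N(C)[S@@](=O)C(C)(C)C)[C@H]([C@@H](C)CCO[Si](C)(C)C(C)(C)C)C=C)c2O[C@@H]1c1ccc(OCc2ccccc2)c(OCc2ccccc2)c1 | intermediate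
19 | methacryloyl chloride | C=C(C)C(=O)Cl | starting material
20 | bis(N-methylamino alcohol) dihydrochloride | C(c1ccccc1)O[C@H]1Cc2c(OCc3ccccc3)c([C@H](NC)[C@H]([C@@H](C)CCO)C=C)c(OCc3ccccc3)c([C@H](NC)[C@H]([C@@H](C)CCO)C=C)c2O[C@@H]1c1ccc(OCc2ccccc2)c(OCc2ccccc2)c1.Cl.Cl | intermediate
21 | bis(N-methyl methacrylamide) diol | C(c1ccccc1)O[C@H]1Cc2c(OCc3ccccc3)c([C@H](N(C)C(=O)C(C)=C)[C@H]([C@@H](C)CCO)C=C)c(OCc3ccccc3)c([C@H](N(C)C(=O)C(C)=C)[C@H]([C@@H](C)CCO)C=C)c2O[C@@H]1c1ccc(OCc2ccccc2)c(OCc2ccccc2)c1 | intermediate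
22 | bis(N-methyl methacrylamide) di-iodide | C(c1ccccc1)O[C@H]1Cc2c(OCc3ccccc3)c([C@H](N(C)C(=O)C(C)=C)[C@H]([C@@H](C)CCI)C=C)c(OCc3ccccc3)c([C@H](N(C)C(=O)C(C)=C)[C@H]([C@@H](C)CCI)C=C)c2O[C@@H]1c1ccc(OCc2ccccc2)c(OCc2ccccc2)c1 | intermediate
23 | pentabenzyl bis[(5R,6R)-5-((S)-4-iodobutan-2-yl)-1,3-dimethyl-5,6-dihydropyridin-2-one], key precursor | C(c1ccccc1)O[C@H]1Cc2c(OCc3ccccc3)c([C@H]3[C@H]([C@@H](C)CCI)C=C(C)C(=O)N3C)c(OCc3ccccc3)c([C@H]3[C@H]([C@@H](C)CCI)C=C(C)C(=O)N3C)c2O[C@@H]1c1ccc(OCc2ccccc2)c(OCc2ccccc2)c1 | intermediate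
24 | pentabenzyl bis(C3 lactam), cis-fused, kinetic C4 configuration (4S) | C(c1ccccc1)O[C@H]1Cc2c(OCc3ccccc3)c([C@H]3[C@H]4[C@H](CC[C@@H]4C)[C@H](C)C(=O)N3C)c(OCc3ccccc3)c([C@H]3[C@H]4[C@H](CC[C@@H]4C)[C@H](C)C(=O)N3C)c2O[C@@H]1c1ccc(OCc2ccccc2)c(OCc2ccccc2)c1 | intermediate
25 | pentabenzyl bis(C3 lactam), target C4 configuration (4R) | C(c1ccccc1)O[C@H]1Cc2c(OCc3ccccc3)c([C@H]3[C@H]4[C@H](CC[C@@H]4C)[C@@H](C)C(=O)N3C)c(OCc3ccccc3)c([C@H]3[C@H]4[C@H](CC[C@@H]4C)[C@@H](C)C(=O)N3C)c2O[C@@H]1c1ccc(OCc2ccccc2)c(OCc2ccccc2)c1 | intermediate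
26 | pentabenzyl bis(N-methylpiperidine) | C(c1ccccc1)O[C@H]1Cc2c(OCc3ccccc3)c([C@H]3[C@H]4[C@H](CC[C@@H]4C)[C@@H](C)CN3C)c(OCc3ccccc3)c([C@H]3[C@H]4[C@H](CC[C@@H]4C)[C@@H](C)CN3C)c2O[C@@H]1c1ccc(OCc2ccccc2)c(OCc2ccccc2)c1 | intermediate
27 | CNP0284716.2 | O[C@H]1Cc2c(O)c([C@H]3[C@H]4[C@H](CC[C@@H]4C)[C@@H](C)CN3C)c(O)c([C@H]3[C@H]4[C@H](CC[C@@H]4C)[C@@H](C)CN3C)c2O[C@@H]1c1ccc(O)c(O)c1 | target

Total step count: 19. Longest linear sequence: 14 steps (steps 6 to 19 from (+)-catechin; the branch from (R)-citronellol, steps 1 to 5 and 11 to 19, is equally long).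

Steps most likely to fail

Step 11. The double addition to a hindered, electron-rich bis-imine may stop at the mono-adduct, and the γ-substituted allylindium may add with poor or reversed relative topicity at C7a (syn instead of anti to nitrogen). The fallback sets C1, C7a and C7 one after another by enolate chemistry. It sets out from 15 and comes back at 17. The enolate of (E)-but-2-enyl acetate (LiN(i-Pr)2, then ClTi(Oi-Pr)3, THF, −78 °C) adds to both imines in a Mannich-type reaction under sulfinyl control of C1 and gives the bis(β-sulfinylamino crotyl ester) F1. A dianionic Ireland–Claisen rearrangement (LiN(SiMe3)2, Me3SiCl, THF, −78 °C to rt; then Me3SiCHN2) through the N,O-chelated enolate and a chair transition state places the new C7a substituent anti to nitrogen and fixes C7 from the E-alkene, giving the bis(methyl ester) F2. Hydroboration of the new vinyl groups (9-BBN; then NaBO3·4H2O) gives the bis(primary alcohol) F3, which is silylated (TBSCl, imidazole) to the bis(silyl ether) F4. Reduction with i-Bu2AlH at −78 °C gives the dialdehyde F5, and Wittig methylenation (Ph3P=CH2) returns to 17.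

Step 16. The C5 radicals may be reduced before they cyclise, or may abstract hydrogen from C1–H, and the two arms may react unevenly. The fallback forms the same bonds by a reductive radical–polar crossover. It sets out from 23 and comes back at 24 (or its C4 epimers, which step 17 converges) without any new compound (F0). SmI2 with HMPA and t-BuOH in THF at −78 °C to 0 °C reduces each iodide to the C5 radical, which closes onto C4a; the C4 radical is then reduced to a samarium enolate and protonated.

Step 9. The second bromine–lithium exchange may be incomplete, and the benzylic positions of the ethers may be metalated, which would give mono-aldehyde and protonated material. The fallback introduces the formyl groups by cross-coupling and oxidative cleavage. It sets out from 11 and comes back at 13. Suzuki–Miyaura coupling of 11 with potassium vinyltrifluoroborate (Pd(OAc)2, SPhos, K3PO4, toluene/H2O, 90 °C) gives the 6,8-divinyl compound F6, and Lemieux–Johnson cleavage (OsO4 catalytic, NaIO4, 2,6-lutidine, dioxane/H2O) returns to 13.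

Further compounds
F1 | step 11 | 6,8-bis{(1R)-1-[(S)-tert-butanesulfinylamino]-3-[(E)-but-2-enyloxy]-3-oxopropyl}-penta-O-benzylcatechin | C(c1ccccc1)O[C@H]1Cc2c(OCc3ccccc3)c([C@H](N[S@@](=O)C(C)(C)C)CC(=O)OC/C=C/C)c(OCc3ccccc3)c([C@H](N[S@@](=O)C(C)(C)C)CC(=O)OC/C=C/C)c2O[C@@H]1c1ccc(OCc2ccccc2)c(OCc2ccccc2)c1
F2 | step 11 | bis(methyl 2-[aryl(sulfinylamino)methyl]-3-methylpent-4-enoate), configured at C1, C7a and C7 as in 17 | C(c1ccccc1)O[C@H]1Cc2c(OCc3ccccc3)c([C@H](N[S@@](=O)C(C)(C)C)[C@H]([C@@H](C)C=C)C(=O)OC)c(OCc3ccccc3)c([C@H](N[S@@](=O)C(C)(C)C)[C@H]([C@@H](C)C=C)C(=O)OC)c2O[C@@H]1c1ccc(OCc2ccccc2)c(OCc2ccccc2)c1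
F3 | step 11 | bis(primary alcohol) from hydroboration of F2 | C(c1ccccc1)O[C@H]1Cc2c(OCc3ccccc3)c([C@H](N[S@@](=O)C(C)(C)C)[C@H]([C@@H](C)CCO)C(=O)OC)c(OCc3ccccc3)c([C@H](N[S@@](=O)C(C)(C)C)[C@H]([C@@H](C)CCO)C(=O)OC)c2O[C@@H]1c1ccc(OCc2ccccc2)c(OCc2ccccc2)c1
F4 | step 11 | bis(tert-butyldimethylsilyl ether) of F3 | C(c1ccccc1)O[C@H]1Cc2c(OCc3ccccc3)c([C@H](N[S@@](=O)C(C)(C)C)[C@H]([C@@H](C)CCO[Si](C)(C)C(C)(C)C)C(=O)OC)c(OCc3ccccc3)c([C@H](N[S@@](=O)C(C)(C)C)[C@H]([C@@H](C)CCO[Si](C)(C)C(C)(C)C)C(=O)OC)c2O[C@@H]1c1ccc(OCc2ccccc2)c(OCc2ccccc2)c1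
F5 | step 11 | dialdehyde from F4 | C(c1ccccc1)O[C@H]1Cc2c(OCc3ccccc3)c([C@H](N[S@@](=O)C(C)(C)C)[C@H]([C@@H](C)CCO[Si](C)(C)C(C)(C)C)C=O)c(OCc3ccccc3)c([C@H](N[S@@](=O)C(C)(C)C)[C@H]([C@@H](C)CCO[Si](C)(C)C(C)(C)C)C=O)c2O[C@@H]1c1ccc(OCc2ccccc2)c(OCc2ccccc2)c1
F0 | step 16 | none | none
F6 | step 9 | 6,8-divinyl-penta-O-benzylcatechin | C(c1ccccc1)O[C@H]1Cc2c(OCc3ccccc3)c(C=C)c(OCc3ccccc3)c(C=C)c2O[C@@H]1c1ccc(OCc2ccccc2)c(OCc2ccccc2)c1
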